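## Structural features

Gnetucleistol F (21) is a 2,3-dihydro-1-benzofuran. Its benzo ring (ring B) carries a methoxy group at C7 and, at C5, an (E)-ethenyl bridge to a 3,5-dihydroxyphenyl ring. The dihydrofuran ring carries a 4-hydroxy-3,5-dimethoxyphenyl (syringyl) ring at C2 and a hydroxymethyl group at C3. The only stereocentres, C2 (R) and C3 (S), are neighbours and their substituents are trans. The O1–C2 bond is a benzylic aryl ether para to a phenol, so it ionises in acid and can open through a para-quinone methide in base or on oxidation. The stilbene forbids hydrogenolysis and strong electrophiles, and the three phenols are easily oxidised. Because C2 can be re-formed through its cation and then settles trans to the C3 substituent, C2 is a dependent centre. The real difficulty is the absolute configuration of C3, a benzylic methine joined to C3a of ring B, to the CH2OH carbon and to C2. The key step exploits the C3(–CH2OH)–C2(–O) array: one carbon on C3 and one oxygen on C2 is the imprint of formaldehyde added across a ring B–CH=CH–syringyl double bond. The electron-poor ring B and the electron-rich syringyl ring tell the two olefin carbons apart.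

## Logic of the disconnections

21 ⇒ 20. Three O–Si bonds are cut (the syringyl oxygen and the two resorcinol oxygens). The phenols must be masked during the base and hydride steps, and one fluoride operation at the end removes all masks. 20 has no free phenol. The forward step must leave the stilbene, the O1–C2 bond and both stereocentres alone, so the phenoxides have to be protonated as they form.

20 ⇒ 14 + 19. The C=C bond of the C5 side chain is cut. This is the most convergent cut and separates the resorcinol ring from the chiral core. 14 contains only the dihydrobenzofuran with a formyl carbon at C5. The forward olefination must be (E)-selective and must tolerate the free primary alcohol of 14.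

14 ⇒ 13 ⇒ 12. No skeletal bond is cut; the C5 carbon is taken back from formyl to hydroxymethyl to ester. The ester level is needed earlier, where it acts as the acceptor on ring B. The forward oxidation must distinguish the benzylic alcohol at C5 from the saturated C3 hydroxymethyl group.

12 ⇒ 9 (through 10 and 11). The O1–C2 bond is cut and the C2 oxygen is put back as part of a formaldehyde acetal that also holds the C3–CH2O oxygen. C2 is under thermodynamic control next to a fixed C3, so its configuration need not be carried; in 9 it is only stored as an acetal C–O bond. The dihydrofuran ring and one stereochemical problem disappear, leaving one ring with one centre that matters (C5 of 9). The forward step must ionise only the benzylic C–O bond of the acetal and close the ring before the cation loses the neighbouring proton.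

9 ⇒ 7 + 8. The C5–C6 bond of the dioxane (C3–CH2 in 21), the C4–O3 bond and the acetal bonds are cut, releasing two molecules of 8. This is the only point where carbon is added to a flat precursor, so it is the place for catalytic asymmetric induction. 9, with a ring and two stereocentres, goes back to achiral, planar 7 and a one-carbon feedstock. The forward step needs carbon delivered to the olefin carbon next to ring B, one olefin face chosen, and nothing else in 7 reacting with an acid-activated aldehyde. For that reason 7 has a single C=C bond, an acyloxy and an ester group on ring B, and a silyl ether (not an unsaturated ether) on the donor ring.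

7 ⇒ 6 + 3. The aryl–vinyl bond between ring B and the olefin is cut. A Heck coupling forms it with (E) geometry from two simple aromatics. The forward step must arylate the terminal olefin carbon and keep the acetate.

6 ⇒ 5 ⇒ 4 and 3 ⇒ 2 ⇒ 1. The O–acyl and C–iodine bonds of 6, and the terminal C=C and O–Si bonds of 3, are cut. Each is a single functional-group operation on a commodity aromatic. The iodination must go ortho to the phenol of 4, which is the only activated free position.

19 ⇒ 18 ⇒ 17 ⇒ 16 ⇒ 15. The C–P bond, the C–Br bond, the alcohol oxidation level and two O–Si bonds are taken back in turn. The bulky silyl groups must survive hydride, bromination and hot phosphite.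

## Other disconnections considered

Alternative 1: The cut is the O1–C2 bond alone, made from a C2–H bond. The forward step would be a two-electron anodic oxidation of the syringyl phenol of the open-chain bis-phenol A2, in which C3 is already set, to the para-quinone methide A3. The ring B phenol oxygen would then add to the methide carbon (C2) and close the ring trans to the C3 hydroxymethyl group, giving the 5-bromo core A1.
- In favour: no protecting groups on the reacting phenols, electrons as the only oxidant, the same thermodynamic trans preference at C2 that the chosen plan uses, and a C5 bromide to which the styryl arm could be attached by one cross-coupling.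
- Against: the step forms no C–C bond and does not create C3, so A2 would still need its own asymmetric synthesis. The oxidation would have to stop at A3 although A1 keeps an oxidisable syringyl phenol next to a benzylic C2–H bond, and the ring B phenol is itself electroactive; over-oxidation to a benzofuran or to quinones is a plausible leak.
- Comparison: in structure both plans treat C2 as the dependent centre. In mechanism the alternative reaches the C2 electrophile under neutral oxidative conditions, not by acid ionisation; on this point, and on the shorter end-game from the bromide, it is the better plan. In step economy it is at best the equal, because what is saved at the end is spent on making A2 enantioenriched, whereas step 6 creates C3 and the C2 oxygen in one catalytic operation from a flat olefin.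

Alternative 2: The cut goes through both the C2–C3 and the O1–C2 bonds, a (4+1) disconnection into the ring B ortho-quinone methide A7 (O1, C7a, C3a, C3) and a one-carbon syringylmethyl ylide (C2). Forward, base would expel toluenesulfinate from the phenolic sulfone A5 to unveil A7. The ylide from the chiral sulfonium salt A6 would add to the exocyclic carbon of A7, and the phenoxide would displace the sulfide to give the protected trans 5-bromo dihydrobenzofuran A4.
- In favour: two ring bonds and both stereocentres in one convergent, mildly basic operation from two achiral halves; the addition and back-side displacement give the trans ring by mechanism; the bromide again shortens the end-game. On convergence and on bonds formed per step this is the better plan.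
- Against: the chirality source is stoichiometric (a recoverable sulfide) and acts on C2, so C3 is fixed only through the diastereoselectivity of the addition. A semi-stabilised benzylic ylide gives less reversible betaine formation than ester-stabilised ylides, so stereocontrol is less assured. A7 carries a CH2 group on its exocyclic carbon, which allows tautomerisation to a vinyl phenol in competition with ylide addition.
- Comparison: structurally it builds the trans ring more directly than the passage from 9 to 12. Mechanistically it avoids a cationic C2 altogether, which is an advantage, but it replaces catalytic control at C3 by reagent control at C2. In step economy the two plans should be close: the ylide route needs separate syntheses of A5 and A6 and an end-game coupling, the chosen route needs the adjustments at the C5 ester.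

Alternative 3: Ring B itself is disconnected. The C7–C6, C5–C4 and C7–C7a bonds are cut, leading back to the dihydrofuran-4-yl diazoketone A9, which already holds the trans C2/C3 pair, and the siloxyalkyne A10. Forward, photochemical Wolff rearrangement of A9 would give the vinylketene A11, which would add A10 in a (2+2) fashion. Four-electron opening of the cyclobutenone, six-electron closure of the dienylketene and tautomerisation would then give the benzo ring as a C7 phenol with a C5 silyl ether, A8.
- In favour: a regiospecific pericyclic cascade under neutral conditions; the stereocentres are made on a small heterocycle and are never exposed to acid afterwards; the two ring B oxygens come out differentiated.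
- Against: ring B with exactly this substitution can be bought as a vanillate, so the step builds what is available. Enantioenriched A9 needs its own multistep asymmetric synthesis. The enol ether and the benzylic C2–O bond of A9 and A11 are sensitive, and the diazo and ynol-ether reagents add handling cost. After A8, O-methylation, silyl removal, sulfonylation and a cross-coupling would still be needed before the styryl arm is in place.
- Comparison: on structure it is the only plan that would adapt easily to analogues with other ring B patterns, and on mildness of the ring-forming step it is the equal or better. On mechanism it moves all the stereochemical work to an earlier, unsolved intermediate. On step economy it is clearly the longest.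

Key step: step 6

Remark (design of 7): the syringyl oxygen is carried as a tri(propan-2-yl)silyl (TIPS) ether and not as an allyl or other unsaturated ether, so that 7 has only one C=C bond when it meets the palladium catalyst in step 5 and the acid/formaldehyde pair in step 6. Ring B is carried as an acetate, installed before the coupling, because an amine removes it without touching the silyl ether or the methyl ester.

Remark (stereochemical check): C5 of 9 (S) becomes C3 of 21 (S) with its ligands in the same spatial order. C4 of 9 (S) has the opposite spatial sense to C2 of 21 (R), as it must in a trans-4,5-diaryl dioxane from an (E)-olefin, and it is re-formed in step 7.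

Remark (assumption): which antipode of the confined acid gives the (5S) centre cannot be predicted for a 1,2-diaryl olefin. Both antipodes are equally accessible, and the one that gives 9 is assumed to be identified in a first small run.

Remark (assumption): 5-iodobenzene-1,3-diol, used only in a fallback, is taken to be a catalogue compound.

## Route

Step 1
Reactants: 1 syringaldehyde (4-hydroxy-3,5-dimethoxybenzaldehyde)
Product: 2 3,5-dimethoxy-4-[tri(propan-2-yl)silyloxy]benzaldehyde
Conditions: i-Pr3SiCl, imidazole, DMAP (cat.), DMF, 40 °C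
Reagents that add atoms: chlorotri(propan-2-yl)silane, CC(C)[Si](Cl)(C(C)C)C(C)C
Why: O-silylation of a phenol; the acidic para-formyl phenol reacts despite its two ortho methoxy groups, and the same flanking groups later shield the Si–O bond from bases.

Step 2
Reactants: 2 3,5-dimethoxy-4-[tri(propan-2-yl)silyloxy]benzaldehyde
Product: 3 (4-ethenyl-2,6-dimethoxyphenoxy)tri(propan-2-yl)silane
Conditions: Ph3PCH3Br (1.3 equiv), NaN(SiMe3)2 (1.25 equiv), THF, 0 °C → rt
Reagents that add atoms: methyltriphenylphosphonium bromide, [Br-].C[P+](c1ccccc1)(c1ccccc1)c1ccccc1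
Why: Wittig methylenation of an aromatic aldehyde; a non-nucleophilic amide base used in slight deficit to the salt leaves no free base that could attack the aryl silyl ether.

Step 3
Reactants: 4 methyl vanillate (methyl 4-hydroxy-3-methoxybenzoate)
Product: 5 methyl 4-hydroxy-3-iodo-5-methoxybenzoate
Conditions: N-iodosuccinimide (1.05 equiv), CF3CO2H (cat.), MeCN, rt
Reagents that add atoms: N-iodosuccinimide, O=C1CCC(=O)N1I
Why: Electrophilic aromatic iodination; the position ortho to the phenol is the only activated free site, since the para position holds the ester and the other ortho position the methoxy group.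

Step 4
Reactants: 5 methyl 4-hydroxy-3-iodo-5-methoxybenzoate
Product: 6 methyl 4-acetoxy-3-iodo-5-methoxybenzoate
Conditions: Ac2O, Et3N, DMAP (cat.), CH2Cl2, rt
Reagents that add atoms: acetic anhydride, CC(=O)OC(C)=O
Why: O-acylation of a phenol; the acetate turns the ring B oxygen into a weak donor for step 6, keeps a free ortho-halophenol out of the coupling, and is later removed by an amine alone.

Step 5
Reactants: 6 methyl 4-acetoxy-3-iodo-5-methoxybenzoate; 3 (4-ethenyl-2,6-dimethoxyphenoxy)tri(propan-2-yl)silane
Product: 7 methyl 4-acetoxy-3-[(E)-2-{3,5-dimethoxy-4-[tri(propan-2-yl)silyloxy]phenyl}ethenyl]-5-methoxybenzoate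
Conditions: Pd(OAc)2 (5 mol%), P(o-tol)3 (10 mol%), Et3N, MeCN, 85 °C
Reagents that add atoms: none
Why: Mizoroki–Heck coupling; oxidative addition of the carbon–iodine bond to zerovalent palladium, syn insertion with the aryl group going to the terminal olefin carbon and syn β-hydride elimination give the (E)-olefin, and 3 offers no second olefin.

Step 6
Reactants: 7 methyl 4-acetoxy-3-[(E)-2-{3,5-dimethoxy-4-[tri(propan-2-yl)silyloxy]phenyl}ethenyl]-5-methoxybenzoate; 8 formaldehyde (charged as paraformaldehyde)
Product: 9 methyl 4-acetoxy-3-[(4S,5S)-4-{3,5-dimethoxy-4-[tri(propan-2-yl)silyloxy]phenyl}-1,3-dioxan-5-yl]-5-methoxybenzoate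
Conditions: (CH2O)n (5 equiv), confined chiral imidodiphosphorimidate acid (BINOL-derived, N-triflyl; 5 mol%), CHCl3, 20 °C
Reagents that add atoms: formaldehyde (= compound 8, two molecules are built in), C=O
Why: The acid protonates a formaldehyde oligomer inside its chiral pocket, and the olefin carbon next to ring B attacks the activated CH2 group while positive charge builds on the carbon next to the syringyl ring; the hemiacetal oxygen at the far end of the same two-formaldehyde unit then collapses onto that carbon in a concerted but highly asynchronous event, and the acid is released. The closest known reaction type is the catalytic asymmetric intermolecular Prins reaction of styrenes with paraformaldehyde to 4-aryl-1,3-dioxanes under confined chiral phosphorus-based Brønsted acids, applied here to an internal aryl olefin; the classical acid-promoted Prins reaction of 1-arylpropenes to 4-aryl-5-methyl-1,3-dioxanes shows that 1,2-disubstituted aryl olefins take part. The one ring formed, the 1,3-dioxane, is closed by C–O bond formation between the hemiacetal oxygen and the benzylic carbon through a chair-like six-membered array, overall a formal (2+2+2) union of one C=C and two C=O units. C5 of the dioxane (the later C3) is set by the olefin face that the chiral counter-anion leaves open to the electrophile. C4 follows from delivery of carbon and oxygen to the same face of the (E)-olefin, which puts the two aryl groups trans and equatorial. The step needs regioselectivity (carbon to the ring B side), secured because the acetoxy and ester groups on ring B and the oxygen-rich syringyl ring let only the syringyl-bearing carbon carry positive charge; chemoselectivity for the olefin over arene CH positions, helped by the tight pocket, the small electrophile and the absence of a second C=C bond; and enantioface selectivity, which rests on the catalyst alone. Only the C5 configuration is carried on, since C4 is re-formed in step 7.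

Step 7
Reactants: 9 methyl 4-acetoxy-3-[(4S,5S)-4-{3,5-dimethoxy-4-[tri(propan-2-yl)silyloxy]phenyl}-1,3-dioxan-5-yl]-5-methoxybenzoate
Product: 12 methyl (2R,3S)-2-{3,5-dimethoxy-4-[tri(propan-2-yl)silyloxy]phenyl}-3-(hydroxymethyl)-7-methoxy-2,3-dihydro-1-benzofuran-5-carboxylate, via phenol dioxane 10 (not isolated), via ring-closed hemiformal 11 (not isolated)
Conditions: pyrrolidine (1.1 equiv), CH2Cl2, rt; then MeOH (10 equiv), CF3CO2H (20 vol%), 0 °C → rt; aq. NaHCO3/MeOH work-up
Reagents that add atoms: none
Why: Aminolysis of the aryl acetate frees the ring B phenol (10); the acid then ionises the C4–O3 bond of the dioxane, the only benzylic donor-stabilised C–O bond, and the neighbouring phenol captures the cation in a five-membered (5-exo) closure, after which hemiformal 11 gives up its formaldehyde to methanol. This is an SN1-type cyclisation of the kind used for phenylcoumaran neolignans; C2 (R) is set here trans to the C3 substituent because the closure is reversible and the trans ring is the more stable one, while C3 is not touched.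

Step 8
Reactants: 12 methyl (2R,3S)-2-{3,5-dimethoxy-4-[tri(propan-2-yl)silyloxy]phenyl}-3-(hydroxymethyl)-7-methoxy-2,3-dihydro-1-benzofuran-5-carboxylate
Product: 13 [(2R,3S)-2-{3,5-dimethoxy-4-[tri(propan-2-yl)silyloxy]phenyl}-7-methoxy-2,3-dihydro-1-benzofuran-3,5-diyl]dimethanol
Conditions: i-Bu2AlH (4 equiv), CH2Cl2, −78 → 0 °C; aq. KNaC4H4O6
Reagents that add atoms: none
Why: Hydride reduction of an aryl ester to the benzylic alcohol; the aryl silyl ether, the cyclic benzylic ether and both stereocentres are inert to the aluminium hydride at low temperature, and the free alcohol only consumes one more equivalent.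

Step 9
Reactants: 13 [(2R,3S)-2-{3,5-dimethoxy-4-[tri(propan-2-yl)silyloxy]phenyl}-7-methoxy-2,3-dihydro-1-benzofuran-3,5-diyl]dimethanol
Product: 14 (2R,3S)-2-{3,5-dimethoxy-4-[tri(propan-2-yl)silyloxy]phenyl}-3-(hydroxymethyl)-7-methoxy-2,3-dihydro-1-benzofuran-5-carbaldehyde
Conditions: MnO2 (activated, excess), CH2Cl2, rt
Reagents that add atoms: none
Why: Chemoselective benzylic oxidation; MnO2 oxidises the C5 benzylic alcohol and leaves the saturated C3 hydroxymethyl group alone.

Step 10
Reactants: 15 3,5-dihydroxybenzaldehyde
Product: 16 3,5-bis[tri(propan-2-yl)silyloxy]benzaldehyde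
Conditions: i-Pr3SiCl (2.4 equiv), imidazole, DMF, rt
Reagents that add atoms: chlorotri(propan-2-yl)silane, CC(C)[Si](Cl)(C(C)C)C(C)C
Why: O-silylation of both phenols; the bulky silyl group is chosen because it resists the alkoxide and amide bases of step 14 better than smaller silyl groups.

Step 11
Reactants: 16 3,5-bis[tri(propan-2-yl)silyloxy]benzaldehyde
Product: 17 {3,5-bis[tri(propan-2-yl)silyloxy]phenyl}methanol
Conditions: NaBH4, MeOH/THF, 0 °C
Reagents that add atoms: none
Why: Borohydride reduction of an aldehyde; aryl silyl ethers of this size are stable to cold methanolic borohydride.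

Step 12
Reactants: 17 {3,5-bis[tri(propan-2-yl)silyloxy]phenyl}methanol
Product: 18 [5-(bromomethyl)-1,3-phenylene]bis(oxy)bis[tri(propan-2-yl)silane]
Conditions: CBr4, PPh3, CH2Cl2, 0 °C
Reagents that add atoms: carbon tetrabromide, BrC(Br)(Br)Br
Why: Appel bromination of a benzylic alcohol under neutral conditions, which generates no free acid that could harm the silyl ethers.

Step 13
Reactants: 18 [5-(bromomethyl)-1,3-phenylene]bis(oxy)bis[tri(propan-2-yl)silane]
Product: 19 diethyl ({3,5-bis[tri(propan-2-yl)silyloxy]phenyl}methyl)phosphonate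
Conditions: P(OEt)3 (neat), 130 °C
Reagents that add atoms: triethyl phosphite, CCOP(OCC)OCC
Why: Michaelis–Arbuzov reaction of a benzylic bromide; it needs no base or fluoride, so the aryl silyl ethers are not at risk.

Step 14
Reactants: 14 (2R,3S)-2-{3,5-dimethoxy-4-[tri(propan-2-yl)silyloxy]phenyl}-3-(hydroxymethyl)-7-methoxy-2,3-dihydro-1-benzofuran-5-carbaldehyde; 19 diethyl ({3,5-bis[tri(propan-2-yl)silyloxy]phenyl}methyl)phosphonate
Product: 20 [(2R,3S)-5-[(E)-2-{3,5-bis[tri(propan-2-yl)silyloxy]phenyl}ethenyl]-2-{3,5-dimethoxy-4-[tri(propan-2-yl)silyloxy]phenyl}-7-methoxy-2,3-dihydro-1-benzofuran-3-yl]methanol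
Conditions: 19 (1.6 equiv), KN(SiMe3)2 (2.6 equiv), THF, −78 °C → rt
Reagents that add atoms: none
Why: Horner–Wadsworth–Emmons olefination; the benzylic phosphonate anion adds to the aldehyde and loses phosphate to give the (E)-stilbene, while the primary alcohol rides as its alkoxide, which the bulky aryl silyl ethers should resist.

Step 15
Reactants: 20 [(2R,3S)-5-[(E)-2-{3,5-bis[tri(propan-2-yl)silyloxy]phenyl}ethenyl]-2-{3,5-dimethoxy-4-[tri(propan-2-yl)silyloxy]phenyl}-7-methoxy-2,3-dihydro-1-benzofuran-3-yl]methanol
Product: 21 gnetucleistol F, 5-[(E)-2-[(2R,3S)-2-(4-hydroxy-3,5-dimethoxyphenyl)-3-(hydroxymethyl)-7-methoxy-2,3-dihydro-1-benzofuran-5-yl]ethenyl]benzene-1,3-diol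
Conditions: Bu4NF (4 equiv), AcOH (4 equiv), THF, 0 °C → rt
Reagents that add atoms: none
Why: Fluoride-induced cleavage of three aryl O–Si bonds, driven by the strength of the Si–F bond; acetic acid protonates each phenoxide as it forms, so the syringyl phenoxide cannot open the O1–C2 bond through a quinone methide, and the stilbene and both stereocentres are untouched.

## Compound list

1 | syringaldehyde (4-hydroxy-3,5-dimethoxybenzaldehyde) | COc1cc(C=O)cc(OC)c1O | starting material
2 | 3,5-dimethoxy-4-[tri(propan-2-yl)silyloxy]benzaldehyde | COc1cc(C=O)cc(OC)c1O[Si](C(C)C)(C(C)C)C(C)C | intermediate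
3 | (4-ethenyl-2,6-dimethoxyphenoxy)tri(propan-2-yl)silane | COc1cc(C=C)cc(OC)c1O[Si](C(C)C)(C(C)C)C(C)C | intermediate
4 | methyl vanillate (methyl 4-hydroxy-3-methoxybenzoate) | COC(=O)c1ccc(O)c(OC)c1 | starting material
5 | methyl 4-hydroxy-3-iodo-5-methoxybenzoate | COC(=O)c1cc(I)c(O)c(OC)c1 | intermediate
6 | methyl 4-acetoxy-3-iodo-5-methoxybenzoate | COC(=O)c1cc(I)c(OC(C)=O)c(OC)c1 | intermediate
7 | methyl 4-acetoxy-3-[(E)-2-{3,5-dimethoxy-4-[tri(propan-2-yl)silyloxy]phenyl}ethenyl]-5-methoxybenzoate | COC(=O)c1cc(OC)c(OC(C)=O)c(/C=C/c2cc(OC)c(O[Si](C(C)C)(C(C)C)C(C)C)c(OC)c2)c1 | intermediate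
8 | formaldehyde (charged as paraformaldehyde) | C=O | starting material
9 | methyl 4-acetoxy-3-[(4S,5S)-4-{3,5-dimethoxy-4-[tri(propan-2-yl)silyloxy]phenyl}-1,3-dioxan-5-yl]-5-methoxybenzoate | CC(C)[Si](C(C)C)(C(C)C)Oc1c(OC)cc([C@H]2OCOC[C@@H]2c3cc(C(=O)OC)cc(OC)c3OC(C)=O)cc1OC | intermediate
10 | methyl 3-[(4S,5S)-4-{3,5-dimethoxy-4-[tri(propan-2-yl)silyloxy]phenyl}-1,3-dioxan-5-yl]-4-hydroxy-5-methoxybenzoate | CC(C)[Si](C(C)C)(C(C)C)Oc1c(OC)cc([C@H]2OCOC[C@@H]2c3cc(C(=O)OC)cc(OC)c3O)cc1OC | intermediate (not isolated)
11 | methyl (2R,3S)-2-{3,5-dimethoxy-4-[tri(propan-2-yl)silyloxy]phenyl}-3-[(hydroxymethoxy)methyl]-7-methoxy-2,3-dihydro-1-benzofuran-5-carboxylate | COc1cc([C@@H]2Oc3c(OC)cc(C(=O)OC)cc3[C@H]2COCO)cc(OC)c1O[Si](C(C)C)(C(C)C)C(C)C | intermediate (not isolated)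
12 | methyl (2R,3S)-2-{3,5-dimethoxy-4-[tri(propan-2-yl)silyloxy]phenyl}-3-(hydroxymethyl)-7-methoxy-2,3-dihydro-1-benzofuran-5-carboxylate | COc1cc([C@@H]2Oc3c(OC)cc(C(=O)OC)cc3[C@H]2CO)cc(OC)c1O[Si](C(C)C)(C(C)C)C(C)C | intermediate
13 | [(2R,3S)-2-{3,5-dimethoxy-4-[tri(propan-2-yl)silyloxy]phenyl}-7-methoxy-2,3-dihydro-1-benzofuran-3,5-diyl]dimethanol | COc1cc([C@@H]2Oc3c(OC)cc(CO)cc3[C@H]2CO)cc(OC)c1O[Si](C(C)C)(C(C)C)C(C)C | intermediate
14 | (2R,3S)-2-{3,5-dimethoxy-4-[tri(propan-2-yl)silyloxy]phenyl}-3-(hydroxymethyl)-7-methoxy-2,3-dihydro-1-benzofuran-5-carbaldehyde | COc1cc([C@@H]2Oc3c(OC)cc(C=O)cc3[C@H]2CO)cc(OC)c1O[Si](C(C)C)(C(C)C)C(C)C | intermediate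
15 | 3,5-dihydroxybenzaldehyde | O=Cc1cc(O)cc(O)c1 | starting material
16 | 3,5-bis[tri(propan-2-yl)silyloxy]benzaldehyde | O=Cc1cc(O[Si](C(C)C)(C(C)C)C(C)C)cc(O[Si](C(C)C)(C(C)C)C(C)C)c1 | intermediate
17 | {3,5-bis[tri(propan-2-yl)silyloxy]phenyl}methanol | OCc1cc(O[Si](C(C)C)(C(C)C)C(C)C)cc(O[Si](C(C)C)(C(C)C)C(C)C)c1 | intermediate
18 | [5-(bromomethyl)-1,3-phenylene]bis(oxy)bis[tri(propan-2-yl)silane] | BrCc1cc(O[Si](C(C)C)(C(C)C)C(C)C)cc(O[Si](C(C)C)(C(C)C)C(C)C)c1 | intermediate
19 | diethyl ({3,5-bis[tri(propan-2-yl)silyloxy]phenyl}methyl)phosphonate | CCOP(=O)(OCC)Cc1cc(O[Si](C(C)C)(C(C)C)C(C)C)cc(O[Si](C(C)C)(C(C)C)C(C)C)c1 | intermediate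
20 | [(2R,3S)-5-[(E)-2-{3,5-bis[tri(propan-2-yl)silyloxy]phenyl}ethenyl]-2-{3,5-dimethoxy-4-[tri(propan-2-yl)silyloxy]phenyl}-7-methoxy-2,3-dihydro-1-benzofuran-3-yl]methanol | COc1cc([C@@H]2Oc3c(OC)cc(/C=C/c4cc(O[Si](C(C)C)(C(C)C)C(C)C)cc(O[Si](C(C)C)(C(C)C)C(C)C)c4)cc3[C@H]2CO)cc(OC)c1O[Si](C(C)C)(C(C)C)C(C)C | intermediate
21 | gnetucleistol F, 5-[(E)-2-[(2R,3S)-2-(4-hydroxy-3,5-dimethoxyphenyl)-3-(hydroxymethyl)-7-methoxy-2,3-dihydro-1-benzofuran-5-yl]ethenyl]benzene-1,3-diol | COc1cc([C@@H]2Oc3c(OC)cc(/C=C/c4cc(O)cc(O)c4)cc3[C@H]2CO)cc(OC)c1O | target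

## Step count and least certain steps

Total step count: 15. Longest linear sequence: 9 steps (steps 1, 2, 5, 6, 7, 8, 9, 14, 15; the sequence from 4 through steps 3, 4, 5 to 15 is equally long).

**Step 6 (key step).** What may go wrong: low turnover and loss of selectivity, because a 1,2-diaryl olefin is bulkier and less nucleophilic than the terminal styrenes on which confined acids are established. Activated formaldehyde may then hydroxymethylate the free CH positions of the syringyl ring, and enantioface discrimination may be weak.

Fallback (auxiliary-controlled aldol in place of the Prins reaction; sets out from 5 and 2, comes back at 12):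
- Benzylation of 5 (BnBr, K2CO3, DMF) gives methyl 4-(benzyloxy)-3-iodo-5-methoxybenzoate F1.
- Palladium-catalysed coupling with the Reformatsky reagent BrZnCH2CO2t-Bu (Pd(dba)2, P(t-Bu)3, THF) gives methyl 4-(benzyloxy)-3-(2-tert-butoxy-2-oxoethyl)-5-methoxybenzoate F2.
- CF3CO2H in CH2Cl2 cleaves the tert-butyl ester to [2-(benzyloxy)-3-methoxy-5-(methoxycarbonyl)phenyl]acetic acid F3.
- The pivaloyl mixed anhydride of F3 (t-BuCOCl, Et3N, LiCl, THF) acylates (R)-4-benzyl-1,3-oxazolidin-2-one to give methyl 4-(benzyloxy)-3-{2-[(4R)-4-benzyl-2-oxo-1,3-oxazolidin-3-yl]-2-oxoethyl}-5-methoxybenzoate F4.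
- Evans syn-aldol addition of its boron enolate (Bu2BOTf, i-Pr2NEt, CH2Cl2, −78 °C) to 2 gives methyl 4-(benzyloxy)-3-{(2R,3R)-1-[(4R)-4-benzyl-2-oxo-1,3-oxazolidin-3-yl]-3-{3,5-dimethoxy-4-[tri(propan-2-yl)silyloxy]phenyl}-3-hydroxy-1-oxopropan-2-yl}-5-methoxybenzoate F5. The later C3 is fixed here by the auxiliary.
- LiBH4 (THF, MeOH, 0 °C) turns the imide carbonyl into the CH2OH group and releases the auxiliary, giving methyl 4-(benzyloxy)-3-[(1R,2S)-1-{3,5-dimethoxy-4-[tri(propan-2-yl)silyloxy]phenyl}-1,3-dihydroxypropan-2-yl]-5-methoxybenzoate F6.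
- Hydrogenolysis (H2, Pd/C, EtOAc) frees the ring B phenol in methyl 3-[(1R,2S)-1-{3,5-dimethoxy-4-[tri(propan-2-yl)silyloxy]phenyl}-1,3-dihydroxypropan-2-yl]-4-hydroxy-5-methoxybenzoate F7.
- CF3CO2H in CH2Cl2 then ionises the benzylic alcohol and closes the ring trans, which gives 12.

**Step 7.** What may go wrong: the C2 cation may live long enough to lose the C3 proton, which erases the C3 centre through a stilbene-type olefin, or to alkylate an electron-rich ring of a second molecule. An acid strong enough to open the dioxane may also begin to cleave the silyl ether.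

Fallback (quinone-methide manifold under much weaker acid; sets out from 9, comes back at 12):
- Bu4NF in wet THF removes both the silyl ether and the aryl acetate, giving methyl 4-hydroxy-3-[(4S,5S)-4-(4-hydroxy-3,5-dimethoxyphenyl)-1,3-dioxan-5-yl]-5-methoxybenzoate F8.
- With the para oxygen free, the C4–O3 bond opens in AcOH/H2O/THF at 40 °C through a protonated para-quinone methide, which the ring B phenol captures; the hemiformal hydrolyses. This gives methyl (2R,3S)-2-(4-hydroxy-3,5-dimethoxyphenyl)-3-(hydroxymethyl)-7-methoxy-2,3-dihydro-1-benzofuran-5-carboxylate F9.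
- The phenol alone is re-silylated through its phenoxide (KOt-Bu, 1.0 equiv, then i-Pr3SiCl, THF, 0 °C; the far less acidic alcohol is not deprotonated), which returns 12.

**Step 5.** What may go wrong: insertion of the electron-rich styrene with the wrong regiochemistry (aryl group to the internal carbon), or decomposition of the catalyst to palladium black before conversion is complete.

Fallback (the position of the new bond is fixed beforehand by a carbon–boron bond; sets out from 3 and 6, comes back at 7):
- Cross-metathesis of 3 with vinylboronic acid pinacol ester (RuCl2(=CHPh)(PCy3)(H2IMes), the second-generation Grubbs catalyst, CH2Cl2, 40 °C) gives {2,6-dimethoxy-4-[(E)-2-(4,4,5,5-tetramethyl-1,3,2-dioxaborolan-2-yl)ethenyl]phenoxy}tri(propan-2-yl)silane F10.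
- Suzuki–Miyaura coupling of F10 with 6 (Pd(PPh3)4, anhydrous K3PO4, 1,4-dioxane, 80 °C) gives 7.

**Step 14.** What may go wrong: migration of a silyl group from an aryl oxygen to the potassium alkoxide of the free primary alcohol, or base-induced desilylation; either leaves phenoxide-bearing partners that react sluggishly. Incomplete (E) selectivity is a lesser concern.

Fallback (Heck coupling in place of carbonyl olefination, with no phosphonate and no silyl ethers on the resorcinol ring; sets out from 14, comes back at 21):
- Wittig methylenation of 14 (Ph3PCH3Br, NaN(SiMe3)2, THF) gives [(2R,3S)-2-{3,5-dimethoxy-4-[tri(propan-2-yl)silyloxy]phenyl}-5-ethenyl-7-methoxy-2,3-dihydro-1-benzofuran-3-yl]methanol F11.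
- Mizoroki–Heck coupling with 5-iodobenzene-1,3-diol (Pd(OAc)2, P(o-tol)3, Et3N, DMF, 90 °C) gives 5-[(E)-2-[(2R,3S)-2-{3,5-dimethoxy-4-[tri(propan-2-yl)silyloxy]phenyl}-3-(hydroxymethyl)-7-methoxy-2,3-dihydro-1-benzofuran-5-yl]ethenyl]benzene-1,3-diol F12.
- The buffered fluoride conditions of step 15 then give 21.

## Further compounds

F1 | step 6 | methyl 4-(benzyloxy)-3-iodo-5-methoxybenzoate | COC(=O)c1cc(I)c(OCc2ccccc2)c(OC)c1
F2 | step 6 | methyl 4-(benzyloxy)-3-(2-tert-butoxy-2-oxoethyl)-5-methoxybenzoate | COC(=O)c1cc(CC(=O)OC(C)(C)C)c(OCc2ccccc2)c(OC)c1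
F3 | step 6 | [2-(benzyloxy)-3-methoxy-5-(methoxycarbonyl)phenyl]acetic acid | COC(=O)c1cc(CC(=O)O)c(OCc2ccccc2)c(OC)c1
F4 | step 6 | methyl 4-(benzyloxy)-3-{2-[(4R)-4-benzyl-2-oxo-1,3-oxazolidin-3-yl]-2-oxoethyl}-5-methoxybenzoate | COC(=O)c1cc(CC(=O)N2[C@H](Cc3ccccc3)COC2=O)c(OCc4ccccc4)c(OC)c1
F5 | step 6 | methyl 4-(benzyloxy)-3-{(2R,3R)-1-[(4R)-4-benzyl-2-oxo-1,3-oxazolidin-3-yl]-3-{3,5-dimethoxy-4-[tri(propan-2-yl)silyloxy]phenyl}-3-hydroxy-1-oxopropan-2-yl}-5-methoxybenzoate | COc1cc([C@H](O)[C@H](C(=O)N2[C@H](Cc3ccccc3)COC2=O)c4cc(C(=O)OC)cc(OC)c4OCc5ccccc5)cc(OC)c1O[Si](C(C)C)(C(C)C)C(C)C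
F6 | step 6 | methyl 4-(benzyloxy)-3-[(1R,2S)-1-{3,5-dimethoxy-4-[tri(propan-2-yl)silyloxy]phenyl}-1,3-dihydroxypropan-2-yl]-5-methoxybenzoate | COc1cc([C@H](O)[C@H](CO)c2cc(C(=O)OC)cc(OC)c2OCc3ccccc3)cc(OC)c1O[Si](C(C)C)(C(C)C)C(C)C
F7 | step 6 | methyl 3-[(1R,2S)-1-{3,5-dimethoxy-4-[tri(propan-2-yl)silyloxy]phenyl}-1,3-dihydroxypropan-2-yl]-4-hydroxy-5-methoxybenzoate | COc1cc([C@H](O)[C@H](CO)c2cc(C(=O)OC)cc(OC)c2O)cc(OC)c1O[Si](C(C)C)(C(C)C)C(C)C
F8 | step 7 | methyl 4-hydroxy-3-[(4S,5S)-4-(4-hydroxy-3,5-dimethoxyphenyl)-1,3-dioxan-5-yl]-5-methoxybenzoate | COc1cc([C@H]2OCOC[C@@H]2c3cc(C(=O)OC)cc(OC)c3O)cc(OC)c1O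
F9 | step 7 | methyl (2R,3S)-2-(4-hydroxy-3,5-dimethoxyphenyl)-3-(hydroxymethyl)-7-methoxy-2,3-dihydro-1-benzofuran-5-carboxylate | COc1cc([C@@H]2Oc3c(OC)cc(C(=O)OC)cc3[C@H]2CO)cc(OC)c1O
F10 | step 5 | {2,6-dimethoxy-4-[(E)-2-(4,4,5,5-tetramethyl-1,3,2-dioxaborolan-2-yl)ethenyl]phenoxy}tri(propan-2-yl)silane | CC(C)[Si](C(C)C)(C(C)C)Oc1c(OC)cc(/C=C/B2OC(C)(C)C(C)(C)O2)cc1OC
F11 | step 14 | [(2R,3S)-2-{3,5-dimethoxy-4-[tri(propan-2-yl)silyloxy]phenyl}-5-ethenyl-7-methoxy-2,3-dihydro-1-benzofuran-3-yl]methanol | COc1cc([C@@H]2Oc3c(OC)cc(C=C)cc3[C@H]2CO)cc(OC)c1O[Si](C(C)C)(C(C)C)C(C)C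
F12 | step 14 | 5-[(E)-2-[(2R,3S)-2-{3,5-dimethoxy-4-[tri(propan-2-yl)silyloxy]phenyl}-3-(hydroxymethyl)-7-methoxy-2,3-dihydro-1-benzofuran-5-yl]ethenyl]benzene-1,3-diol | COc1cc([C@@H]2Oc3c(OC)cc(/C=C/c4cc(O)cc(O)c4)cc3[C@H]2CO)cc(OC)c1O[Si](C(C)C)(C(C)C)C(C)C
A1 | alternative 1 | 4-[(2R,3S)-5-bromo-3-(hydroxymethyl)-7-methoxy-2,3-dihydro-1-benzofuran-2-yl]-2,6-dimethoxyphenol | COc1cc([C@@H]2Oc3c(OC)cc(Br)cc3[C@H]2CO)cc(OC)c1O
A2 | alternative 1 | 4-bromo-2-[(2S)-1-hydroxy-3-(4-hydroxy-3,5-dimethoxyphenyl)propan-2-yl]-6-methoxyphenol | COc1cc(C[C@H](CO)c2cc(Br)cc(OC)c2O)cc(OC)c1O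
A3 | alternative 1 | 4-[(2S)-2-(5-bromo-2-hydroxy-3-methoxyphenyl)-3-hydroxypropylidene]-2,6-dimethoxycyclohexa-2,5-dien-1-one | COC1=CC(=C[C@H](CO)c2cc(Br)cc(OC)c2O)C=C(OC)C1=O
A4 | alternative 2 | {(2R,3S)-5-bromo-2-[3,5-dimethoxy-4-(methoxymethoxy)phenyl]-7-methoxy-2,3-dihydro-1-benzofuran-3-yl}methoxy(tert-butyl)dimethylsilane | COCOc1c(OC)cc([C@@H]2Oc3c(OC)cc(Br)cc3[C@H]2CO[Si](C)(C)C(C)(C)C)cc1OC
A5 | alternative 2 | 4-bromo-2-{2-[tert-butyl(dimethyl)silyloxy]-1-(4-methylbenzenesulfonyl)ethyl}-6-methoxyphenol (racemic) | COc1cc(Br)cc(C(CO[Si](C)(C)C(C)(C)C)S(=O)(=O)c2ccc(C)cc2)c1O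
A6 | alternative 2 | (2R,5R)-1-{[3,5-dimethoxy-4-(methoxymethoxy)phenyl]methyl}-2,5-dimethylthiolan-1-ium tetrafluoroborate (one antipode drawn) | C[C@@H]1CC[C@@H](C)[S+]1Cc1cc(OC)c(OCOC)c(OC)c1.F[B-](F)(F)F
A7 | alternative 2 | 4-bromo-6-{2-[tert-butyl(dimethyl)silyloxy]ethylidene}-2-methoxycyclohexa-2,4-dien-1-one | COC1=CC(Br)=CC(=CCO[Si](C)(C)C(C)(C)C)C1=O
A8 | alternative 3 | (2R,3S)-3-{[tert-butyl(dimethyl)silyloxy]methyl}-2-[3,5-dimethoxy-4-(methoxymethoxy)phenyl]-5-[tri(propan-2-yl)silyloxy]-2,3-dihydro-1-benzofuran-7-ol | COCOc1c(OC)cc([C@@H]2Oc3c(O)cc(O[Si](C(C)C)(C(C)C)C(C)C)cc3[C@H]2CO[Si](C)(C)C(C)(C)C)cc1OC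
A9 | alternative 3 | 1-[(2R,3S)-3-{[tert-butyl(dimethyl)silyloxy]methyl}-2-[3,5-dimethoxy-4-(methoxymethoxy)phenyl]-2,3-dihydrofuran-4-yl]-2-diazoethan-1-one | O=C(C=[N+]=[N-])C1=CO[C@@H](c2cc(OC)c(OCOC)c(OC)c2)[C@@H]1CO[Si](C)(C)C(C)(C)C
A10 | alternative 3 | ethynyloxytri(propan-2-yl)silane | C#CO[Si](C(C)C)(C(C)C)C(C)C
A11 | alternative 3 | 2-[(2R,3S)-3-{[tert-butyl(dimethyl)silyloxy]methyl}-2-[3,5-dimethoxy-4-(methoxymethoxy)phenyl]-2,3-dihydrofuran-4-yl]ethen-1-one | O=C=CC1=CO[C@@H](c2cc(OC)c(OCOC)c(OC)c2)[C@@H]1CO[Si](C)(C)C(C)(C)C
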